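**Retrosynthetic overview**

1. Locants (daucane numbering): C1 = ring-fusion C(CH3), C2/C3 = CH2, C4 = C(OH)(iPr), C5 = ring-fusion CH, C6 = CH–O-anisoyl, C7 = CH2, C8 = C(CH3)=, C9 = =CH, C10 = CHOH; five-membered ring C1–C5, seven-membered ring C5–C10 + C1; β is the face of the C1 methyl group.
2. Endgame disconnections: the C6 ester, the C8 methyl group (from an enol triflate) and H-5/O-6 (syn hydroboration of a C5=C6 alkene) lead back to a hydroazulene 5,8-diene 8-triflate.
3. The seven-membered ring is closed last, by an oxyanion-accelerated [3,3] shift of a cis-1,2-dialkenylcyclopropanolate (temporary cyclopropane C6–C7–C8): C6–C8 breaks, C1–C10 forms, and the quaternary C1 and the C10 carbinol are set together.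
4. Enabling feature: in the seven-membered ring the two (latent) alkenes C5=C6 and C8=C9 are separated only by the CH2 group C7 and face the C1–C10 bond. This is a cyclohepta-1,4-diene, i.e. a cis-divinylcyclopropane retron, with oxygen at C10 (enol-ether terminus) and at C8 (enolate oxygen, later exchanged for CH3). The cyclopropanol comes from a Kulinkovich union of a C5–C7 diene with a C8–C10 β-alkoxyacrylate.
5. The five-membered ring is made first, from (S)-terpinen-4-ol by ozonolysis/aldol ring contraction, which keeps the C4 carbinol stereocentre and turns the ring alkene into C6, C5=C1 and the C1 methyl. Ring order: cyclopentene, temporary cyclopropane, cycloheptadiene.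

Key step: step 7

Assumption: (S)-(+)-terpinen-4-ol of high enantiomeric purity is taken as a commercial starting material (natural material of lower ee would have to be upgraded first).

**Route**

Step 1
Reactants: 1 (S)-(+)-terpinen-4-ol
Product: 2 (S)-triethyl[(1-isopropyl-4-methylcyclohex-3-en-1-yl)oxy]silane
Conditions: TESOTf, 2,6-lutidine, CH2Cl2, 0 °C to rt
Reagents that add atoms: triethylsilyl trifluoromethanesulfonate, CC[Si](CC)(CC)OS(=O)(=O)C(F)(F)F
Why: Silylation of a tertiary alcohol with a silyl triflate and a hindered base is reliable, does not touch the C4 stereocentre, and blocks retro-aldol and alkoxide chemistry in the following steps.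

Step 2
Reactants: 2 (S)-triethyl[(1-isopropyl-4-methylcyclohex-3-en-1-yl)oxy]silane
Product: 4 (S)-3-isopropyl-6-oxo-3-[(triethylsilyl)oxy]heptanal, via ozonide 3 (not isolated)
Conditions: O3, CH2Cl2, −78 °C; then PPh3, −78 °C to rt
Reagents that add atoms: ozone, [O-][O+]=O
Why: Ozonolysis with reductive work-up cleaves the only C=C bond to a methyl ketone and an aldehyde, and the quaternary stereocentre is remote from the reacting atoms.

Step 3
Reactants: 4 (S)-3-isopropyl-6-oxo-3-[(triethylsilyl)oxy]heptanal
Product: 6 (R)-5-isopropyl-2-methyl-5-[(triethylsilyl)oxy]cyclopent-1-ene-1-carbaldehyde, via aldol adduct 5 (not isolated)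
Conditions: Bn2NH·TFA (cat.), toluene, 50 °C
Reagents that add atoms: none
Why: Amine-catalysed intramolecular aldol condensation (the enamine of the aldehyde adds to the methyl ketone, then dehydration) is the established route from 6-oxoheptanals to 2-methylcyclopent-1-enecarbaldehydes and is preferred under amine catalysis over the ketone-enolate mode; no new stereocentre is formed.

Step 4
Reactants: 6 (R)-5-isopropyl-2-methyl-5-[(triethylsilyl)oxy]cyclopent-1-ene-1-carbaldehyde
Product: 7 (R)-triethyl[(1-isopropyl-3-methyl-2-vinylcyclopent-2-en-1-yl)oxy]silane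
Conditions: Ph3PCH3Br, KOtBu, THF, 0 °C to rt
Reagents that add atoms: methylenetriphenylphosphorane (from methyltriphenylphosphonium bromide and KOtBu), C=P(c1ccccc1)(c1ccccc1)c1ccccc1
Why: Wittig methylenation works on hindered cycloalkenecarbaldehydes of this type and creates no stereocentre.

Step 5
Reactants: 8 4-methoxybenzyl alcohol; 9 methyl propiolate
Product: 10 methyl (E)-3-[(4-methoxybenzyl)oxy]acrylate
Conditions: N-methylmorpholine (cat.), CH2Cl2, rt
Reagents that add atoms: none
Why: Amine-catalysed oxa-Michael addition of an alcohol to a propiolate gives the β-alkoxyacrylate with the thermodynamically preferred E geometry.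

Step 6
Reactants: 7 (R)-triethyl[(1-isopropyl-3-methyl-2-vinylcyclopent-2-en-1-yl)oxy]silane; 10 methyl (E)-3-[(4-methoxybenzyl)oxy]acrylate
Product: 12 (1R,2S)-cis-1,2-dialkenylcyclopropan-1-ol (C8 carbinol; C9=C10 E-enol ether; cyclopentenyl on C6), via titanacyclopropane 11 (not isolated)
Conditions: ClTi(OiPr)3, c-C5H9MgCl (slow addition), THF, rt; mild basic work-up
Reagents that add atoms: none
Why: Kulinkovich hydroxycyclopropanation in its olefin-exchange variant: the cyclopentene–titanium complex exchanges with the monosubstituted vinyl group of 7 to give 11, which adds to the ester carbonyl of 10 through its CH2–Ti bond and closes the three-membered ring with retention at C6, so that, as is general for this reaction, the two carbon substituents end up cis (OH trans to the cyclopentenyl group); relative to C4, titanium is expected to bind the π-face turned away from C4 when the vinyl group twists with its CH2 terminus toward the C4 oxygen and away from the isopropyl group.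

Step 7
Reactants: 12 (1R,2S)-cis-1,2-dialkenylcyclopropan-1-ol
Product: 15 hydroazulene-5,8-dien-8-yl triflate (C1β-CH3; C10α-OPMB; C4β-OTES), via potassium cyclopropanolate 13 (not isolated), via potassium enolate 14 (not isolated)
Conditions: KHMDS, THF, −78 to −20 °C; then N-(5-chloro-2-pyridyl)triflimide, −78 to 0 °C
Reagents that add atoms: N-(5-chloropyridin-2-yl)bis(trifluoromethanesulfonyl)imide, O=S(=O)(N(c1ccc(Cl)cn1)S(=O)(=O)C(F)(F)F)C(F)(F)F
Why: Deprotonation gives cyclopropanolate 13, whose cis-disposed alkenyl groups undergo an oxyanion-accelerated [3,3] shift (cis-divinylcyclopropane/oxy-Cope rearrangement) through the boat transition state: the strained C6–C8 bond breaks, C1–C10 forms, and the regiodefined C8 enolate 14 is O-triflated in situ. The closest known reaction type is the rearrangement of cis-1,2-dialkenylcyclopropanols and of the cyclopropanolates of acylsilane-based [3+4] annulations to cyclohept-4-enones, combined with standard enolate trapping by an N-aryl triflimide. The seven-membered ring is closed by sigmatropic ring expansion of the three-membered ring (suprafacial on both allyl units), so both ring alkenes (C5=C6, C8=C9) are necessarily cis and no exo/endo question arises. C1 (quaternary) and C10 are set by the boat geometry: the E-substituents of the two termini (O-PMB on C10, ring carbon C2 on C1) become cis, which places the C1 methyl trans to the C10 oxygen, and their absolute sense is relayed from the cyclopropane carbons C6 and C8 fixed in step 6. The step needs rearrangement to win over heterolytic opening of the cyclopropanolate, which the cis relationship and the low temperature should secure, and O-sulfonylation of the kinetic C8 enolate before proton transfer or β-elimination of the C10 alkoxy group, which trapping at −78 °C should secure.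

Step 8
Reactants: 15 hydroazulene-5,8-dien-8-yl triflate
Product: 17 trans-fused C6α-alcohol (H-5α; C8 enol triflate retained), via alkylborane 16 (not isolated)
Conditions: BH3·THF, THF, 0 °C to rt; then 30% H2O2, aq. NaOAc, 0 °C to rt
Reagents that add atoms: hydrogen peroxide, OO
Why: Hydroboration–oxidation adds H and OH syn and anti-Markovnikov to the trisubstituted C5=C6 alkene (the enol triflate alkene is deactivated) from the α-face, opposite the angular C1 methyl and the C4 silyloxy group as in the hydroboration of Δ5-steroids, so H-5 and O-6 both become α (trans ring fusion), and the oxidation proceeds with retention.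

Step 9
Reactants: 17 trans-fused C6α-alcohol; 18 4-methoxybenzoyl chloride
Product: 19 C6α 4-methoxybenzoate (C8 enol triflate; C10α-OPMB; C4β-OTES)
Conditions: DMAP, Et3N, CH2Cl2, rt
Reagents that add atoms: none
Why: DMAP-catalysed acylation of the only free hydroxyl group installs the final ester, which also serves as the C6 protecting group; no stereocentre changes.

Step 10
Reactants: 19 C6α 4-methoxybenzoate
Product: 20 C8-methyl compound (4-O-TES and 10-O-PMB derivative of the target)
Conditions: MeZnCl, Pd(PPh3)4 (cat.), THF, 50 °C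
Reagents that add atoms: methylzinc chloride, C[Zn]Cl
Why: Negishi coupling of an alkenyl triflate with a methylzinc reagent is general, tolerates the ester and both ethers, and the position and geometry of C8=C9 are fixed by the triflate.

Step 11
Reactants: 20 C8-methyl compound
Product: 21 10-O-(4-methoxybenzyl) ether of the target
Conditions: HF·pyridine, pyridine, THF, 0 °C to rt
Reagents that add atoms: none
Why: Fluoride cleaves the tertiary triethylsilyl ether, and the buffered, non-basic medium avoids acyl migration from O-6 and leaves the ester and the PMB ether intact.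

Step 12
Reactants: 21 10-O-(4-methoxybenzyl) ether of the target
Product: 22 target, CNP0211568.1
Conditions: DDQ, CH2Cl2/pH 7 buffer, 0 °C
Reagents that add atoms: none
Why: DDQ cleaves the p-methoxybenzyl ether oxidatively (benzylic hydride abstraction, hydrolysis of the oxocarbenium ion) to free the C10 hydroxyl, while the 4-methoxybenzoate, which has no benzylic C–H, is not attacked.

**Compound list**

1 | (S)-(+)-terpinen-4-ol, (S)-1-isopropyl-4-methylcyclohex-3-en-1-ol | CC1=CC[C@](O)(C(C)C)CC1 | starting material
2 | (S)-triethyl[(1-isopropyl-4-methylcyclohex-3-en-1-yl)oxy]silane | CC1=CC[C@](O[Si](CC)(CC)CC)(C(C)C)CC1 | intermediate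
3 | secondary ozonide (1,2,4-trioxolane across the former C=C) of 2, ozonide carbons as a mixture | CC12CC[C@@](O[Si](CC)(CC)CC)(C(C)C)CC(OO1)O2 | intermediate (not isolated)
4 | (S)-3-isopropyl-6-oxo-3-[(triethylsilyl)oxy]heptanal | CC(=O)CC[C@@](O[Si](CC)(CC)CC)(C(C)C)CC=O | intermediate
5 | aldol adduct, 2-hydroxy-5-isopropyl-2-methyl-5-[(triethylsilyl)oxy]cyclopentane-1-carbaldehyde (C4 as in 4, new centres as a mixture) | CC1(O)CC[C@@](O[Si](CC)(CC)CC)(C(C)C)C1C=O | intermediate (not isolated)
6 | (R)-5-isopropyl-2-methyl-5-[(triethylsilyl)oxy]cyclopent-1-ene-1-carbaldehyde | O=CC1=C(C)CC[C@@]1(O[Si](CC)(CC)CC)C(C)C | intermediate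
7 | (R)-triethyl[(1-isopropyl-3-methyl-2-vinylcyclopent-2-en-1-yl)oxy]silane | C=CC1=C(C)CC[C@@]1(O[Si](CC)(CC)CC)C(C)C | intermediate
8 | 4-methoxybenzyl alcohol | OCc1ccc(OC)cc1 | starting material
9 | methyl propiolate | C#CC(=O)OC | starting material
10 | methyl (E)-3-[(4-methoxybenzyl)oxy]acrylate | COC(=O)/C=C/OCc1ccc(OC)cc1 | intermediate
11 | diisopropoxytitanacyclopropane formed from the vinyl group of 7 (Ti bonded to C6 and C7) | CC(C)O[Ti]1(OC(C)C)CC1C2=C(C)CC[C@@]2(O[Si](CC)(CC)CC)C(C)C | intermediate (not isolated)
12 | (1R,2S)-1-{(E)-2-[(4-methoxybenzyl)oxy]vinyl}-2-{(R)-5-isopropyl-2-methyl-5-[(triethylsilyl)oxy]cyclopent-1-en-1-yl}cyclopropan-1-ol (alkenyl groups cis) | O[C@]1(/C=C/OCc3ccc(OC)cc3)C[C@H]1C2=C(C)CC[C@@]2(O[Si](CC)(CC)CC)C(C)C | intermediate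
13 | potassium alkoxide of 12 | [K]O[C@]1(/C=C/OCc3ccc(OC)cc3)C[C@H]1C2=C(C)CC[C@@]2(O[Si](CC)(CC)CC)C(C)C | intermediate (not isolated)
14 | potassium C8 enolate of the ring-expanded hydroazulenone (C8=C9 enolate, C5=C6 alkene, C1β-CH3, C10α-OPMB, C4β-OTES, C4α-iPr) | [K]OC1=C[C@@H](OCc2ccc(OC)cc2)[C@@]3(C)CC[C@@](O[Si](CC)(CC)CC)(C(C)C)C3=CC1 | intermediate (not isolated)
15 | hydroazulene-5,8-dien-8-yl trifluoromethanesulfonate (C5=C6 and C8=C9, C1β-CH3, C10α-OPMB, C4β-OTES, C4α-iPr) | O=S(=O)(OC1=C[C@@H](OCc2ccc(OC)cc2)[C@@]3(C)CC[C@@](O[Si](CC)(CC)CC)(C(C)C)C3=CC1)C(F)(F)F | intermediate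
16 | C6α-alkylborane from 15 (H-5α, drawn as the monoalkylborane) | B[C@H]2CC(OS(=O)(=O)C(F)(F)F)=C[C@@H](OCc1ccc(OC)cc1)[C@@]3(C)CC[C@@](O[Si](CC)(CC)CC)(C(C)C)[C@H]23 | intermediate (not isolated)
17 | trans-fused C6α-alcohol (H-5α, C8 enol triflate with C8=C9, C10α-OPMB, C4β-OTES) | O[C@H]2CC(OS(=O)(=O)C(F)(F)F)=C[C@@H](OCc1ccc(OC)cc1)[C@@]3(C)CC[C@@](O[Si](CC)(CC)CC)(C(C)C)[C@H]23 | intermediate
18 | 4-methoxybenzoyl chloride | COc1ccc(C(Cl)=O)cc1 | starting material
19 | C6α 4-methoxybenzoate of 17 | COc1ccc(C(=O)O[C@H]2CC(OS(=O)(=O)C(F)(F)F)=C[C@@H](OCc4ccc(OC)cc4)[C@@]3(C)CC[C@@](O[Si](CC)(CC)CC)(C(C)C)[C@H]23)cc1 | intermediate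
20 | 4-O-triethylsilyl, 10-O-(4-methoxybenzyl) derivative of the target (C8-CH3, C8=C9) | COc1ccc(C(=O)O[C@H]2CC(C)=C[C@@H](OCc4ccc(OC)cc4)[C@@]3(C)CC[C@@](O[Si](CC)(CC)CC)(C(C)C)[C@H]23)cc1 | intermediate
21 | 10-O-(4-methoxybenzyl) ether of the target | COc1ccc(C(=O)O[C@H]2CC(C)=C[C@@H](OCc4ccc(OC)cc4)[C@@]3(C)CC[C@@](O)(C(C)C)[C@H]23)cc1 | intermediate
22 | CNP0211568.1: trans-fused daucane, 1β-CH3, 4β-OH, 4α-iPr, H-5α, 6α-(4-methoxybenzoyloxy), C8=C9, 10α-OH | COc1ccc(C(=O)O[C@H]2CC(C)=C[C@@H](O)[C@@]3(C)CC[C@@](O)(C(C)C)[C@H]23)cc1 | target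

**Step count and risks**

Total step count: 12. Longest linear sequence: 11 steps (steps 1–4 and 6–12; step 5 is a one-step side branch).

The three steps most likely to fail:

Step 6. The hindered, conjugated vinyl group of 7 may exchange onto titanium too slowly, so that 10 is consumed by the cyclopentene-derived titanacycle, and control of the vinyl π-face by C4 may be incomplete. Fallback (sets out from 7, returns at 12): the titanacyclopropane is generated without olefin exchange, by the classical Kulinkovich protocol with the fragment as the Grignard component. Hydroboration of the terminal vinyl group of 7 (9-BBN; H2O2, NaOH) should give the primary alcohol F1, an Appel reaction (CBr4, PPh3) the bromide F2, and magnesium insertion the Grignard reagent F3. Two equivalents of F3 with Ti(OiPr)4 and 10 generate 11 by β-hydride abstraction in the dialkyltitanium (one equivalent is sacrificed as the alkane) and should give 12. This answers the exchange problem only; the facial sense is inherent to 11 in both variants.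

Step 7. The cyclopropanolate may open heterolytically to a homoenolate instead of rearranging, the shift may be slow because the C1 terminus is fully substituted, or the C10 alkoxy group may be lost from enolate 14 by β-elimination before triflation. Fallback (sets out from 12, returns at 15): 12 is silylated (TMS-imidazole) to the trimethylsilyl ether F4, which is heated (toluene, 80–110 °C) for the neutral divinylcyclopropane rearrangement to the regiodefined silyl enol ether F5. MeLi (THF, 0 °C) releases the lithium enolate F6, which is triflated with the same N-aryl triflimide to give 15.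

Step 8. Facial selectivity may be poor (borane adding to the β-face would give the cis-fused 5β-H/6β-ol), or addition at the hindered alkene may be sluggish. Fallback (sets out from 15, returns at the target 22): a temporary silicon tether from the α-oriented C10 oxygen. DDQ frees the C10 alcohol F7, and ClSiMe2H/Et3N gives the hydrosilyl ether F8. Pt(0)–divinyltetramethyldisiloxane-catalysed intramolecular hydrosilylation delivers Si–H to the α-face, silicon to C6 and hydrogen to C5 (closure onto C5 would put silicon on a fully substituted carbon), to give the six-membered cyclic siloxane F9. Tamao oxidation (H2O2, KF, KHCO3) should give the 6α,10α-diol F10; acylation with 18 at the less hindered C6 hydroxyl (C10–OH is neopentylic) gives the monoester F11, Negishi methylation the C8-methyl compound F12, and HF·pyridine the target 22.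

Further compounds
F1 | step 6 | 2-{(R)-5-isopropyl-2-methyl-5-[(triethylsilyl)oxy]cyclopent-1-en-1-yl}ethan-1-ol | OCCC1=C(C)CC[C@@]1(O[Si](CC)(CC)CC)C(C)C
F2 | step 6 | (R)-{[2-(2-bromoethyl)-1-isopropyl-3-methylcyclopent-2-en-1-yl]oxy}triethylsilane | BrCCC1=C(C)CC[C@@]1(O[Si](CC)(CC)CC)C(C)C
F3 | step 6 | Grignard reagent from F2 | Br[Mg]CCC1=C(C)CC[C@@]1(O[Si](CC)(CC)CC)C(C)C
F4 | step 7 | trimethylsilyl ether of 12 | C[Si](C)(C)O[C@]1(/C=C/OCc3ccc(OC)cc3)C[C@H]1C2=C(C)CC[C@@]2(O[Si](CC)(CC)CC)C(C)C
F5 | step 7 | C8 trimethylsilyl enol ether of the ring-expanded hydroazulenone (C8=C9, C5=C6) | C[Si](C)(C)OC1=C[C@@H](OCc2ccc(OC)cc2)[C@@]3(C)CC[C@@](O[Si](CC)(CC)CC)(C(C)C)C3=CC1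
F6 | step 7 | lithium C8 enolate (lithium analogue of 14) | [Li]OC1=C[C@@H](OCc2ccc(OC)cc2)[C@@]3(C)CC[C@@](O[Si](CC)(CC)CC)(C(C)C)C3=CC1
F7 | step 8 | C10α-alcohol from 15 (PMB removed) | O=S(=O)(OC1=C[C@@H](O)[C@@]3(C)CC[C@@](O[Si](CC)(CC)CC)(C(C)C)C3=CC1)C(F)(F)F
F8 | step 8 | C10-O-dimethylsilyl (Si–H) ether of F7 | O=S(=O)(OC1=C[C@@H](O[SiH](C)C)[C@@]3(C)CC[C@@](O[Si](CC)(CC)CC)(C(C)C)C3=CC1)C(F)(F)F
F9 | step 8 | cyclic siloxane, SiMe2 bridging O-10 and C6 on the α-face (H-5α) | C[Si]7(C)[C@H]2CC(OS(=O)(=O)C(F)(F)F)=C[C@@H](O7)[C@@]3(C)CC[C@@](O[Si](CC)(CC)CC)(C(C)C)[C@H]23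
F10 | step 8 | 6α,10α-diol (C8 enol triflate, C4β-OTES) | O[C@H]2CC(OS(=O)(=O)C(F)(F)F)=C[C@@H](O)[C@@]3(C)CC[C@@](O[Si](CC)(CC)CC)(C(C)C)[C@H]23
F11 | step 8 | C6α 4-methoxybenzoate of F10 | COc1ccc(C(=O)O[C@H]2CC(OS(=O)(=O)C(F)(F)F)=C[C@@H](O)[C@@]3(C)CC[C@@](O[Si](CC)(CC)CC)(C(C)C)[C@H]23)cc1
F12 | step 8 | 4-O-triethylsilyl ether of the target | COc1ccc(C(=O)O[C@H]2CC(C)=C[C@@H](O)[C@@]3(C)CC[C@@](O[Si](CC)(CC)CC)(C(C)C)[C@H]23)cc1
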